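**Strategy**

Everything rests on cutting the bond between the syringyl CH2 and C3 of the butane chain. The 1,4-dioxygenated C1–C4 backbone is tied up temporarily as a γ-butyrolactone ring (one CH2O carbon as the C=O), which turns C3 into an enolate carbon next to the existing veratrylmethyl stereocentre. Alkylation of this lithium enolate with 4-pivaloyloxy-3,5-dimethoxybenzyl bromide should join both aryl halves and set the second stereocentre trans in one operation. LiAlH4 then opens the ring and frees the phenol at once, and a lipase acetylates only the two primary alcohols. The first stereocentre comes from Rh-catalysed asymmetric hydrogenation of a Stobbe half-ester.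

Key step: step 7

Assumption: the (S,S) antipode of Et-DuPhos is taken as the one that delivers (R)-4; the sense would be checked on lactone 6 (sign of rotation, chiral HPLC) before the key step, and the (R,R) ligand used instead if it proves opposite.

**Route**

Step 1
Reactants: 1 3,4-dimethoxybenzaldehyde (veratraldehyde); 2 dimethyl succinate
Product: 3 (E)-4-(3,4-dimethoxyphenyl)-3-(methoxycarbonyl)but-3-enoic acid
Conditions: NaOMe (2 equiv), MeOH, reflux; then aq. HCl
Reagents that add atoms: none
Why: Stobbe condensation (aldol addition, lactonisation and E1cB ring opening in one flask) should give the E-alkylidene succinate with the ester conjugated and the free acid on the CH2 arm, the differentiation the later reduction needs.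

Step 2
Reactants: 3 (E)-4-(3,4-dimethoxyphenyl)-3-(methoxycarbonyl)but-3-enoic acid
Product: 4 (R)-4-(3,4-dimethoxyphenyl)-3-(methoxycarbonyl)butanoic acid
Conditions: H2 (5 bar), [((S,S)-Et-DuPhos)Rh(cod)]OTf (0.5 mol %), NaOMe (0.1 equiv), MeOH, rt
Reagents that add atoms: none
Why: Rh(I)-catalysed asymmetric hydrogenation of a β-aryl itaconate half-ester, in which the carboxylate binds rhodium beside the alkene and the C2-symmetric bisphospholane selects the alkene face, should set the benzyl-bearing stereocentre as R.

Step 3
Reactants: 4 (R)-4-(3,4-dimethoxyphenyl)-3-(methoxycarbonyl)butanoic acid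
Product: 6 (R)-4-(3,4-dimethoxybenzyl)dihydrofuran-2(3H)-one, via (R)-4-(3,4-dimethoxyphenyl)-3-(hydroxymethyl)butanoic acid 5 (not isolated)
Conditions: KOH (1 equiv), EtOH; CaCl2, NaBH4, EtOH, −10 °C to rt; then 3 M HCl, rt
Reagents that add atoms: none
Why: Calcium borohydride made in situ should reduce the methyl ester but not the potassium carboxylate, and acidification closes the γ-lactone (lactonisation) without touching the stereocentre.

Step 4
Reactants: 7 4-hydroxy-3,5-dimethoxybenzaldehyde (syringaldehyde)
Product: 8 4-formyl-2,6-dimethoxyphenyl pivalate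
Conditions: PivCl, Et3N, DMAP (cat.), CH2Cl2, 0 °C to rt
Reagents that add atoms: pivaloyl chloride, CC(C)(C)C(=O)Cl
Why: DMAP-catalysed O-acylation of the phenol gives a hindered aryl ester, flanked by two methoxy groups, that should resist an enolate at −78 °C yet be cleaved by LiAlH4.

Step 5
Reactants: 8 4-formyl-2,6-dimethoxyphenyl pivalate
Product: 9 4-(hydroxymethyl)-2,6-dimethoxyphenyl pivalate
Conditions: NaBH4, THF/EtOH, 0 °C
Reagents that add atoms: none
Why: Chemoselective borohydride reduction of the aryl aldehyde, with the hindered pivalate expected to be inert at 0 °C.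

Step 6
Reactants: 9 4-(hydroxymethyl)-2,6-dimethoxyphenyl pivalate
Product: 10 4-(bromomethyl)-2,6-dimethoxyphenyl pivalate
Conditions: PBr3 (0.4 equiv), CH2Cl2, 0 °C
Reagents that add atoms: phosphorus tribromide, BrP(Br)Br
Why: PBr3 activates the benzylic hydroxyl and bromide displaces it (SN2), and the aryl pivalate should tolerate the HBr formed at 0 °C.

Step 7
Reactants: 6 (R)-4-(3,4-dimethoxybenzyl)dihydrofuran-2(3H)-one; 10 4-(bromomethyl)-2,6-dimethoxyphenyl pivalate
Product: 12 4-{[(3R,4R)-4-(3,4-dimethoxybenzyl)-2-oxotetrahydrofuran-3-yl]methyl}-2,6-dimethoxyphenyl pivalate, via lithium (R)-4-(3,4-dimethoxybenzyl)-4,5-dihydrofuran-2-olate 11 (not isolated)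
Conditions: LDA (1.05 equiv), THF, −78 °C; then 10, DMPU, −78 to −40 °C; aq. NH4Cl
Reagents that add atoms: none
Why: LDA deprotonates C3 of 6 to the planar lithium enolate 11, which attacks the benzylic carbon of 10 in an SN2 reaction, with DMPU loosening the enolate aggregate. The closest known reaction type is the trans-selective α-alkylation of β-substituted γ-butyrolactone enolates (1,2-asymmetric induction). No ring is closed; the lactone is already present and serves only as a temporary scaffold for the C1–C4 chain. The new stereocentre at C3 is controlled by the C4 3,4-dimethoxybenzyl group, which shields one face of the five-membered enolate, so the electrophile should enter anti and give the 3R,4R trans product. The step needs monoalkylation over dialkylation and C-alkylation over acyl transfer from the aryl ester; the first is secured by one equivalent of base at −78 °C and the hindered α-carbon of the product, the second by the tert-butyl group and the two ortho methoxy groups around the pivalate carbonyl.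

Step 8
Reactants: 12 4-{[(3R,4R)-4-(3,4-dimethoxybenzyl)-2-oxotetrahydrofuran-3-yl]methyl}-2,6-dimethoxyphenyl pivalate
Product: 13 (2R,3R)-2-(3,4-dimethoxybenzyl)-3-(4-hydroxy-3,5-dimethoxybenzyl)butane-1,4-diol
Conditions: LiAlH4 (excess), THF, 0 °C to rt; aq. Rochelle salt, then dilute citric acid to pH 6
Reagents that add atoms: none
Why: Hydride reduction should open the lactone to the 1,4-diol and cleave the aryl pivalate in the same flask, and with the carbonyl gone neither stereocentre can epimerise, so the trans relationship is carried into the 2R,3R chain.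

Step 9
Reactants: 13 (2R,3R)-2-(3,4-dimethoxybenzyl)-3-(4-hydroxy-3,5-dimethoxybenzyl)butane-1,4-diol
Product: 14 Justin C, (2R,3R)-2-(3,4-dimethoxybenzyl)-3-(4-hydroxy-3,5-dimethoxybenzyl)butane-1,4-diyl diacetate
Conditions: immobilised Candida antarctica lipase B (Novozym 435), vinyl acetate (excess), MTBE/THF, 40 °C
Reagents that add atoms: vinyl acetate, C=COC(C)=O
Why: Lipase (serine hydrolase) catalysed irreversible transesterification with an enol ester should transfer acetyl to the two primary aliphatic alcohols only, because phenols are not accepted as acyl acceptors, so the hindered 4-OH stays free and no stereocentre is involved.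

**Compound list**

1 | 3,4-dimethoxybenzaldehyde (veratraldehyde) | COc1ccc(C=O)cc1OC | starting material
2 | dimethyl succinate | COC(=O)CCC(=O)OC | starting material
3 | (E)-4-(3,4-dimethoxyphenyl)-3-(methoxycarbonyl)but-3-enoic acid | COC(=O)/C(CC(=O)O)=C/c1ccc(OC)c(OC)c1 | intermediate
4 | (R)-4-(3,4-dimethoxyphenyl)-3-(methoxycarbonyl)butanoic acid | COC(=O)[C@@H](CC(=O)O)Cc1ccc(OC)c(OC)c1 | intermediate
5 | (R)-4-(3,4-dimethoxyphenyl)-3-(hydroxymethyl)butanoic acid | OC[C@@H](CC(=O)O)Cc1ccc(OC)c(OC)c1 | intermediate
6 | (R)-4-(3,4-dimethoxybenzyl)dihydrofuran-2(3H)-one | O=C1C[C@@H](Cc2ccc(OC)c(OC)c2)CO1 | intermediate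
7 | 4-hydroxy-3,5-dimethoxybenzaldehyde (syringaldehyde) | COc1cc(C=O)cc(OC)c1O | starting material
8 | 4-formyl-2,6-dimethoxyphenyl pivalate | COc1cc(C=O)cc(OC)c1OC(=O)C(C)(C)C | intermediate
9 | 4-(hydroxymethyl)-2,6-dimethoxyphenyl pivalate | COc1cc(CO)cc(OC)c1OC(=O)C(C)(C)C | intermediate
10 | 4-(bromomethyl)-2,6-dimethoxyphenyl pivalate | COc1cc(CBr)cc(OC)c1OC(=O)C(C)(C)C | intermediate
11 | lithium (R)-4-(3,4-dimethoxybenzyl)-4,5-dihydrofuran-2-olate | [Li+].[O-]C1=C[C@@H](Cc2ccc(OC)c(OC)c2)CO1 | intermediate
12 | 4-{[(3R,4R)-4-(3,4-dimethoxybenzyl)-2-oxotetrahydrofuran-3-yl]methyl}-2,6-dimethoxyphenyl pivalate | COc1ccc(C[C@H]2COC(=O)[C@@H]2Cc2cc(OC)c(OC(=O)C(C)(C)C)c(OC)c2)cc1OC | intermediate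
13 | (2R,3R)-2-(3,4-dimethoxybenzyl)-3-(4-hydroxy-3,5-dimethoxybenzyl)butane-1,4-diol | COc1ccc(C[C@@H](CO)[C@H](CO)Cc2cc(OC)c(O)c(OC)c2)cc1OC | intermediate
14 | Justin C, (2R,3R)-2-(3,4-dimethoxybenzyl)-3-(4-hydroxy-3,5-dimethoxybenzyl)butane-1,4-diyl diacetate | COc1ccc(C[C@@H](COC(C)=O)[C@H](COC(C)=O)Cc2cc(OC)c(O)c(OC)c2)cc1OC | target

**Step count**

Total step count: 9
Longest linear sequence: 6 steps (steps 1, 2, 3, 7, 8, 9 from veratraldehyde; equally steps 4, 5, 6, 7, 8, 9 from syringaldehyde)

**Steps most likely to fail**

Step 7 (key alkylation). The risks are acyl transfer from the aryl pivalate to the enolate, over-alkylation at C3 through proton exchange between product and enolate, and incomplete anti facial selectivity. The fallback sets out from 6 (with 7 for the electrophile) and comes back at 13; it forms the same bond by an aldol reaction in place of the SN2 reaction. Syringaldehyde 7 would be benzylated (BnBr, K2CO3, DMF) to 4-(benzyloxy)-3,5-dimethoxybenzaldehyde F1. The enolate 11, made from 6 as before, would be added to F1 at −78 °C, again anti to the C4 benzyl group, to give the trans aldol adduct (4R)-3-[(4-benzyloxy-3,5-dimethoxyphenyl)(hydroxy)methyl]-4-(3,4-dimethoxybenzyl)dihydrofuran-2(3H)-one F2, whose carbinol carbon may be a mixture without consequence. Hydrogenolysis (H2, Pd/C, AcOH, cat. HClO4) should remove the benzylic hydroxyl and the O-benzyl group together to give (3R,4R)-4-(3,4-dimethoxybenzyl)-3-(4-hydroxy-3,5-dimethoxybenzyl)dihydrofuran-2(3H)-one F3. LiAlH4 reduction of F3 would give triol 13.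

Step 9 (lipase acetylation). The risk is that the enzyme turns over the hindered, β-branched diol slowly, so that acylation stalls after the first acetyl transfer. The fallback sets out from 13 and comes back at 14, using chemical discrimination in place of enzymatic. Exhaustive acetylation (Ac2O, pyridine, DMAP) would give the triacetate (2R,3R)-2-(4-acetoxy-3,5-dimethoxybenzyl)-3-(3,4-dimethoxybenzyl)butane-1,4-diyl diacetate F4. Chemoselective aminolysis of the aryl acetate (pyrrolidine, 1.1 equiv, CH2Cl2, 0 °C) should then free the phenol alone, since the aryloxide is by far the better leaving group, and give 14.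

Step 2 (asymmetric hydrogenation). The risk is insufficient enantiofacial discrimination on the electron-rich aryl substrate, or erosion by the minor Z isomer of 3. The fallback sets out from 3 and comes back at 4, using classical resolution in place of asymmetric catalysis. Hydrogenation of 3 over Pd/C (H2, MeOH) would give the racemic half-ester 4-(3,4-dimethoxyphenyl)-3-(methoxycarbonyl)butanoic acid F5. Crystallisation with 1-phenylethylamine (whichever antipode gives the less soluble salt of the R acid) should give the diastereomerically pure salt 1-phenylethylammonium (R)-4-(3,4-dimethoxyphenyl)-3-(methoxycarbonyl)butanoate F6. Acidification of F6 releases 4.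

**Further compounds**

F1 | step 7 | 4-(benzyloxy)-3,5-dimethoxybenzaldehyde | COc1cc(C=O)cc(OC)c1OCc1ccccc1
F2 | step 7 | (4R)-3-[(4-benzyloxy-3,5-dimethoxyphenyl)(hydroxy)methyl]-4-(3,4-dimethoxybenzyl)dihydrofuran-2(3H)-one, ring substituents trans, carbinol carbon unassigned | COc1ccc(C[C@H]2COC(=O)[C@@H]2C(O)c2cc(OC)c(OCc3ccccc3)c(OC)c2)cc1OC
F3 | step 7 | (3R,4R)-4-(3,4-dimethoxybenzyl)-3-(4-hydroxy-3,5-dimethoxybenzyl)dihydrofuran-2(3H)-one | COc1ccc(C[C@H]2COC(=O)[C@@H]2Cc2cc(OC)c(O)c(OC)c2)cc1OC
F4 | step 9 | (2R,3R)-2-(4-acetoxy-3,5-dimethoxybenzyl)-3-(3,4-dimethoxybenzyl)butane-1,4-diyl diacetate | COc1ccc(C[C@@H](COC(C)=O)[C@H](COC(C)=O)Cc2cc(OC)c(OC(C)=O)c(OC)c2)cc1OC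
F5 | step 2 | racemic 4-(3,4-dimethoxyphenyl)-3-(methoxycarbonyl)butanoic acid | COC(=O)C(CC(=O)O)Cc1ccc(OC)c(OC)c1
F6 | step 2 | 1-phenylethylammonium (R)-4-(3,4-dimethoxyphenyl)-3-(methoxycarbonyl)butanoate, single diastereomer, cation drawn without its configuration | COC(=O)[C@@H](CC(=O)[O-])Cc1ccc(OC)c(OC)c1.CC([NH3+])c1ccccc1
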